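The flavanone is disconnected across ring C at O1–C2 and C3–C4. C2 carries ring B, whose 4'-OH lies para and 2'-OMe ortho to C1', so C2–C3 is the vinyl group of an electron-rich para-hydroxystyrene, while O1–C8a–C4a–C4 is an ortho-quinone methide of ring A. One chiral-acid-catalysed inverse-demand hetero-Diels–Alder reaction therefore closes ring C, forms both bonds and sets C2 as (S), with C4 arriving as a methyl ether at the alcohol oxidation level. The partners are a 3-prenylated, 4,6-bis-MOM salicylaldehyde with its 2-OH free (quinone methide source, with trimethyl orthoformate) and the unprotected B-ring styrene.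

Key step: step 6

Assumption: the sense of induction of the chiral phosphoric acid cannot be assigned in advance; the (R)-catalyst is written, and its antipode is to be used if the first run leads to the (2R,4R) series.

Step 1
Reactants: 1 2,4,6-trihydroxybenzaldehyde; 2 prenyl bromide (1-bromo-3-methylbut-2-ene)
Product: 3 2,4,6-trihydroxy-3-(3-methylbut-2-en-1-yl)benzaldehyde
Conditions: 2 (1.0 equiv), DBU (1.1 equiv), THF, 0 °C → rt
Reagents that add atoms: none
Why: C-alkylation of the ambident phloroglucinaldehyde phenoxide (a Friedel–Crafts-type C-allylation) occurs at a ring CH; the two free ring positions are equivalent, so only one mono-C-prenyl constitution can form, and one equivalent of bromide at low temperature should limit bis- and O-alkylation.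

Step 2
Reactants: 3 2,4,6-trihydroxy-3-(3-methylbut-2-en-1-yl)benzaldehyde
Product: 4 2-hydroxy-4,6-bis(methoxymethoxy)-3-(3-methylbut-2-en-1-yl)benzaldehyde
Conditions: MOMCl (2.2 equiv), i-Pr2NEt (3 equiv), CH2Cl2, 0 °C
Reagents that add atoms: chloromethyl methyl ether, COCCl
Why: MOM ether formation (O-alkylation) should take the acidic para-OH first and then the less hindered ortho-OH, leaving free the OH that is flanked by the prenyl group and hydrogen-bonded to the formyl group.

Step 3
Reactants: 5 4-hydroxy-2-methoxybenzaldehyde; 2 prenyl bromide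
Product: 6 2-methoxy-4-[(3-methylbut-2-en-1-yl)oxy]benzaldehyde
Conditions: 2 (1.2 equiv), K2CO3 (1.5 equiv), acetone, reflux
Reagents that add atoms: none
Why: Williamson ether synthesis; the unhindered phenoxide displaces the primary allylic bromide by SN2 at oxygen.

Step 4
Reactants: 6 2-methoxy-4-[(3-methylbut-2-en-1-yl)oxy]benzaldehyde
Product: 8 4-hydroxy-2-methoxy-5-(2-methylbut-3-en-2-yl)benzaldehyde, via Claisen dienone 7 (not isolated)
Conditions: EtOH–H2O (4:1), sealed tube, 130–140 °C
Reagents that add atoms: none
Why: Aromatic Claisen rearrangement, accelerated by the protic medium: the [3,3] shift delivers the allyl unit with inversion, as the 1,1-dimethylallyl group, to C5 (C3 is crowded between two oxygen substituents), and dienone 7 tautomerises to the phenol.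

Step 5
Reactants: 8 4-hydroxy-2-methoxy-5-(2-methylbut-3-en-2-yl)benzaldehyde
Product: 9 4-ethenyl-5-methoxy-2-(2-methylbut-3-en-2-yl)phenol
Conditions: Ph3PCH3Br (3 equiv), KOtBu (3 equiv), THF, 0 °C → rt; aq. NH4Cl work-up; stored cold with BHT
Reagents that add atoms: methyltriphenylphosphonium bromide, C[P+](c1ccccc1)(c1ccccc1)c1ccccc1.[Br-]
Why: Wittig methylenation; the excess ylide first deprotonates the phenol and then converts the less electrophilic phenoxide-aldehyde into the terminal alkene, with no stereochemical issue.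

Step 6
Reactants: 4 2-hydroxy-4,6-bis(methoxymethoxy)-3-(3-methylbut-2-en-1-yl)benzaldehyde; 9 4-ethenyl-5-methoxy-2-(2-methylbut-3-en-2-yl)phenol
Product: 12 4-[(2S,4S)-4-methoxy-5,7-bis(methoxymethoxy)-8-(3-methylbut-2-en-1-yl)-3,4-dihydro-2H-chromen-2-yl]-5-methoxy-2-(2-methylbut-3-en-2-yl)phenol, via dimethyl acetal 10 (not isolated), via ortho-quinone methide 11 (not isolated)
Conditions: (R)-TRIP [(R)-3,3'-bis(2,4,6-triisopropylphenyl)-1,1'-binaphthyl-2,2'-diyl hydrogen phosphate] (10 mol %), HC(OMe)3 (1.5 equiv), 9 (1.5 equiv), 4 Å MS, PhMe, −20 → 0 °C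
Reagents that add atoms: trimethyl orthoformate, COC(OC)OC
Why: Proposed new method: the phosphoric acid converts 4 and the orthoformate into acetal 10, which ionises with loss of methanol to the 4-methoxy ortho-quinone methide 11 held by the phosphate through its dienone oxygen; the unsubstituted CH2 terminus of the vinyl group of 9, whose 4-OH is hydrogen-bonded to the P=O oxygen, attacks the methide carbon to form C3–C4, and the positive charge developing at C2, delocalised into ring B as a para-quinone methide, is quenched by O1 in a concerted but asynchronous inverse-electron-demand hetero-Diels–Alder addition. The closest known reaction types are the achiral-acid three-component synthesis of 2,4-cis-4-alkoxyflavans from salicylaldehydes, orthoformates and styrenes and the chiral phosphoric acid-catalysed [4+2] addition of ortho-quinone methides to hydroxystyrenes; new here is their combination on this heavily oxygenated pair. Ring C closes as the six-membered ring of the [4+2] adduct (heterodiene O1=C8a–C4a=C4 plus the two vinyl carbons), the O1–C2 bond forming last; if stepwise, this is a 6-exo-trig addition of the phenoxide oxygen to the para-quinone methide. C4 is set by the chiral phosphate, which binds both partners and leaves one face of the quinone methide open, and C2 is set relative to C4 by the endo transition state with ring B under the heterodiene, giving the 2,4-cis and hence (2S,4S) adduct. The step needs regio-, chemo- and enantioselectivity: the push–pull polarity of donor-substituted styrene terminus and oxocarbenium-like methide carbon fixes the orientation, the non-conjugated prenyl and 1,1-dimethylallyl alkenes are far less nucleophilic than the styrene and are not protonated by the weak acid, and the free 4'-OH together with the quinone methide oxygen supplies the two hydrogen-bond contacts on which facial control rests.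

Step 7
Reactants: 12 the (2S,4S)-4-methoxyflavan
Product: 13 (2S)-2-[4-hydroxy-2-methoxy-5-(2-methylbut-3-en-2-yl)phenyl]-5,7-bis(methoxymethoxy)-8-(3-methylbut-2-en-1-yl)-3,4-dihydro-2H-chromen-4-ol (C4 epimers, used as the mixture)
Conditions: pyridinium p-toluenesulfonate (0.2 equiv), acetone–H2O (4:1), rt
Reagents that add atoms: water, O
Why: SN1 solvolysis of an activated benzylic ether: C4 has O1 and the 5-OMOM oxygen ortho and the 7-OMOM oxygen para, so it should ionise under buffered weak acid far more readily than the C2–O1 bond or the aryl MOM ethers, and excess water captures the cation; C4 may epimerise but C2 is untouched.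

Step 8
Reactants: 13 the (2S)-flavan-4-ol
Product: 14 (2S)-2-[4-hydroxy-2-methoxy-5-(2-methylbut-3-en-2-yl)phenyl]-5,7-bis(methoxymethoxy)-8-(3-methylbut-2-en-1-yl)-2,3-dihydro-4H-chromen-4-one
Conditions: MnO2 (activated, 15 equiv), CH2Cl2, rt
Reagents that add atoms: none
Why: MnO2 oxidation of an activated benzylic alcohol under neutral heterogeneous conditions should convert both C4 epimers into one ketone while sparing the isolated alkenes, the MOM ethers and the hindered phenol; without base there is no retro-oxa-Michael opening, so C2 stays (S).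

Step 9
Reactants: 14 the (2S)-bis-MOM flavanone
Product: 15 (2S)-5,7-dihydroxy-2-[4-hydroxy-2-methoxy-5-(2-methylbut-3-en-2-yl)phenyl]-8-(3-methylbut-2-en-1-yl)-2,3-dihydro-4H-chromen-4-one (target)
Conditions: HCl (1.25 M in MeOH), rt → 40 °C
Reagents that add atoms: none
Why: Acid-catalysed acetal methanolysis removes both aryl MOM ethers (the 5-O-MOM assisted by the peri carbonyl); dilute acid near room temperature is chosen so that the prenyl and 1,1-dimethylallyl groups are not cyclised onto the neighbouring phenols and the C2–O1 bond is not opened.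

Compound list
1 | 2,4,6-trihydroxybenzaldehyde | O=Cc1c(O)cc(O)cc1O | starting material
2 | prenyl bromide (1-bromo-3-methylbut-2-ene) | CC(C)=CCBr | starting material
3 | 2,4,6-trihydroxy-3-(3-methylbut-2-en-1-yl)benzaldehyde | O=Cc1c(O)cc(O)c(CC=C(C)C)c1O | intermediate
4 | 2-hydroxy-4,6-bis(methoxymethoxy)-3-(3-methylbut-2-en-1-yl)benzaldehyde | O=Cc1c(O)c(CC=C(C)C)c(OCOC)cc1OCOC | intermediate
5 | 4-hydroxy-2-methoxybenzaldehyde | COc1cc(O)ccc1C=O | starting material
6 | 2-methoxy-4-[(3-methylbut-2-en-1-yl)oxy]benzaldehyde | COc1cc(OCC=C(C)C)ccc1C=O | intermediate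
7 | 4-formyl-3-methoxy-6-(2-methylbut-3-en-2-yl)cyclohexa-2,4-dien-1-one (racemic, not isolated) | O=CC1=CC(C(C)(C)C=C)C(=O)C=C1OC | intermediate
8 | 4-hydroxy-2-methoxy-5-(2-methylbut-3-en-2-yl)benzaldehyde | COc1cc(O)c(C(C)(C)C=C)cc1C=O | intermediate
9 | 4-ethenyl-5-methoxy-2-(2-methylbut-3-en-2-yl)phenol | C=Cc1cc(C(C)(C)C=C)c(O)cc1OC | intermediate
10 | 2-(dimethoxymethyl)-3,5-bis(methoxymethoxy)-6-(3-methylbut-2-en-1-yl)phenol (not isolated) | COC(OC)c1c(O)c(CC=C(C)C)c(OCOC)cc1OCOC | intermediate
11 | 6-(methoxymethylidene)-3,5-bis(methoxymethoxy)-2-(3-methylbut-2-en-1-yl)cyclohexa-2,4-dien-1-one (not isolated; alkene geometry not assigned) | COC=C1C(=O)C(CC=C(C)C)=C(OCOC)C=C1OCOC | intermediate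
12 | 4-[(2S,4S)-4-methoxy-5,7-bis(methoxymethoxy)-8-(3-methylbut-2-en-1-yl)-3,4-dihydro-2H-chromen-2-yl]-5-methoxy-2-(2-methylbut-3-en-2-yl)phenol (2,4-cis) | CO[C@H]1C[C@@H](c2cc(C(C)(C)C=C)c(O)cc2OC)Oc2c(CC=C(C)C)c(OCOC)cc(OCOC)c12 | intermediate
13 | (2S)-2-[4-hydroxy-2-methoxy-5-(2-methylbut-3-en-2-yl)phenyl]-5,7-bis(methoxymethoxy)-8-(3-methylbut-2-en-1-yl)-3,4-dihydro-2H-chromen-4-ol (C4 epimers) | OC1C[C@@H](c2cc(C(C)(C)C=C)c(O)cc2OC)Oc2c(CC=C(C)C)c(OCOC)cc(OCOC)c12 | intermediate
14 | (2S)-2-[4-hydroxy-2-methoxy-5-(2-methylbut-3-en-2-yl)phenyl]-5,7-bis(methoxymethoxy)-8-(3-methylbut-2-en-1-yl)-2,3-dihydro-4H-chromen-4-one | O=C1C[C@@H](c2cc(C(C)(C)C=C)c(O)cc2OC)Oc2c(CC=C(C)C)c(OCOC)cc(OCOC)c12 | intermediate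
15 | (2S)-5,7-dihydroxy-2-[4-hydroxy-2-methoxy-5-(2-methylbut-3-en-2-yl)phenyl]-8-(3-methylbut-2-en-1-yl)-2,3-dihydro-4H-chromen-4-one | C=CC(C)(C)c1cc([C@@H]2CC(=O)c3c(O)cc(O)c(CC=C(C)C)c3O2)c(OC)cc1O | target

Total step count: 9 (steps 1–2 for the aldehyde, 3–5 for the styrene, 6–9 after convergence).
Longest linear sequence: 7 steps (steps 3, 4, 5, 6, 7, 8 and 9, from 5).

Steps most likely to fail

Step 6 (carries the label). Several processes could defeat it:
- The weak acid may turn over too slowly in acetal ionisation.
- Facial selectivity may be poor, because the 1,1-dimethylallyl group beside the 4'-OH and the OMOM group beside the methide carbon disturb the two-point binding.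
- The electron-rich ring A of the product may capture the quinone methide in a Friedel–Crafts reaction.
- The styrene may oligomerise under acid.

The fallback sets out from 4 and 9 and comes back at 14. It replaces asymmetric catalysis by the established racemic reaction and a late resolution. The three components are combined under known achiral conditions for 2,4-cis-4-alkoxyflavans (Sc(OTf)3 5 mol %, HC(OMe)3, CH2Cl2, 0 °C), which should give, by way of 10 and 11, the racemic 2,4-cis-4-methoxyflavan F1. The exchange and oxidation of steps 7 and 8 then lead through the racemic flavan-4-ol F2 to the racemic bis-MOM flavanone F3. F3 is resolved by preparative HPLC on an amylose tris(3,5-dimethylphenylcarbamate) phase, and the (2S) fraction is 14.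

Step 7. The acid may ionise the C2–O1 bond as well, since ring B with its free 4'-OH and 2'-OMe stabilises that cation. This would epimerise C2 relative to C4 and erode the enantiomeric purity after oxidation. Loss of a C3 proton to the flav-3-ene is a second drain. The fallback sets out from 12 and comes back at 15. It changes the electronic design rather than the acid: the 4'-OH is acetylated (Ac2O, pyridine, 4-(dimethylamino)pyridine cat., CH2Cl2, 0 °C) to the 4'-O-acetyl 4-methoxyflavan F4. The acetoxy group makes ring B a much poorer donor, so the C4 exchange can be driven with stronger aqueous acid (TsOH, THF–H2O, rt) to the 4'-O-acetyl flavan-4-ol F5 without touching C2. With the phenol masked, Dess–Martin periodinane (NaHCO3, CH2Cl2, 0 °C) then gives the 4'-O-acetyl bis-MOM flavanone F6. Methanolic HCl finally cleaves the acetate and both MOM ethers in one operation to 15.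

Step 2. The second MOM group may not discriminate cleanly between the two ortho hydroxyl groups, giving the isomer with the free OH remote from the prenyl group, and over-protection can occur. The fallback sets out from 1 and comes back at 4. It fixes the constitution by a sigmatropic shift instead of by selective protection:
- Bis-MOM protection of 1 (MOMCl 2.1 equiv, i-Pr2NEt, CH2Cl2, 0 °C) can give only one hydrogen-bonded monophenol, 2-hydroxy-4,6-bis(methoxymethoxy)benzaldehyde F7.
- Its O-alkylation with 3-chloro-3-methylbut-1-yne (DBU, CuCl2 cat., MeCN, 0 °C) gives the 1,1-dimethylpropargyl ether F8.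
- Semi-hydrogenation (H2, Pd/CaCO3 poisoned with Pb(OAc)2, quinoline, EtOAc) gives the 1,1-dimethylallyl ether F9.
- Aromatic Claisen rearrangement of F9 (PhMe, 110 °C) moves the allyl unit with inversion to the only free ortho position, so the prenyl group of 4 necessarily ends up next to the liberated OH.

Further compounds
F1 | step 6 | racemic 2,4-cis form of 12: 4-[4-methoxy-5,7-bis(methoxymethoxy)-8-(3-methylbut-2-en-1-yl)-3,4-dihydro-2H-chromen-2-yl]-5-methoxy-2-(2-methylbut-3-en-2-yl)phenol | COC1CC(c2cc(C(C)(C)C=C)c(O)cc2OC)Oc2c(CC=C(C)C)c(OCOC)cc(OCOC)c12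
F2 | step 6 | racemic form of 13: 2-[4-hydroxy-2-methoxy-5-(2-methylbut-3-en-2-yl)phenyl]-5,7-bis(methoxymethoxy)-8-(3-methylbut-2-en-1-yl)-3,4-dihydro-2H-chromen-4-ol | OC1CC(c2cc(C(C)(C)C=C)c(O)cc2OC)Oc2c(CC=C(C)C)c(OCOC)cc(OCOC)c12
F3 | step 6 | racemic form of 14: 2-[4-hydroxy-2-methoxy-5-(2-methylbut-3-en-2-yl)phenyl]-5,7-bis(methoxymethoxy)-8-(3-methylbut-2-en-1-yl)-2,3-dihydro-4H-chromen-4-one | O=C1CC(c2cc(C(C)(C)C=C)c(O)cc2OC)Oc2c(CC=C(C)C)c(OCOC)cc(OCOC)c12
F4 | step 7 | 4-[(2S,4S)-4-methoxy-5,7-bis(methoxymethoxy)-8-(3-methylbut-2-en-1-yl)-3,4-dihydro-2H-chromen-2-yl]-5-methoxy-2-(2-methylbut-3-en-2-yl)phenyl acetate | CO[C@H]1C[C@@H](c2cc(C(C)(C)C=C)c(OC(C)=O)cc2OC)Oc2c(CC=C(C)C)c(OCOC)cc(OCOC)c12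
F5 | step 7 | 4-[(2S)-4-hydroxy-5,7-bis(methoxymethoxy)-8-(3-methylbut-2-en-1-yl)-3,4-dihydro-2H-chromen-2-yl]-5-methoxy-2-(2-methylbut-3-en-2-yl)phenyl acetate (C4 epimers) | OC1C[C@@H](c2cc(C(C)(C)C=C)c(OC(C)=O)cc2OC)Oc2c(CC=C(C)C)c(OCOC)cc(OCOC)c12
F6 | step 7 | 4-[(2S)-5,7-bis(methoxymethoxy)-8-(3-methylbut-2-en-1-yl)-4-oxo-3,4-dihydro-2H-chromen-2-yl]-5-methoxy-2-(2-methylbut-3-en-2-yl)phenyl acetate | O=C1C[C@@H](c2cc(C(C)(C)C=C)c(OC(C)=O)cc2OC)Oc2c(CC=C(C)C)c(OCOC)cc(OCOC)c12
F7 | step 2 | 2-hydroxy-4,6-bis(methoxymethoxy)benzaldehyde | O=Cc1c(O)cc(OCOC)cc1OCOC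
F8 | step 2 | 2,4-bis(methoxymethoxy)-6-[(2-methylbut-3-yn-2-yl)oxy]benzaldehyde | O=Cc1c(OC(C)(C)C#C)cc(OCOC)cc1OCOC
F9 | step 2 | 2,4-bis(methoxymethoxy)-6-[(2-methylbut-3-en-2-yl)oxy]benzaldehyde | O=Cc1c(OC(C)(C)C=C)cc(OCOC)cc1OCOC
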